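The flavonol is disconnected across ring C at O1–C2 and C3–C4. C2, with its 4-methoxyphenyl group, and C3 are drawn from a β-nitrostyrene; O1, C8a, C4a and C4 belong to a salicylaldehyde that already carries all four methoxy groups of ring A. A single amine-catalysed oxa-Michael/Henry/dehydration cascade forms both bonds and closes ring C as a 3-nitro-2H-chromene, the nitro group serving as a placeholder for the C3 oxygen. The step exploits the 1,2-relationship of the heteroatom-bearing C3 and the C4 carbonyl, with C4 bound to ring A ortho to O1. The precursor, 2-hydroxy-3,4,5,6-tetramethoxybenzaldehyde, is made in two steps from 1,2,3,4-tetramethoxybenzene.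

Key step: step 3

Remark: the target is achiral; every stereocentre formed on the way is racemic and is destroyed when ring C becomes the pyranone, so no stereocontrol is needed. Compounds 1 and 7 are taken as purchasable.

Step 1
Reactants: 1 1,2,3,4-tetramethoxybenzene
Product: 4 2,3,4,5-tetramethoxyphenol, via aryllithium 2 (not isolated), via lithium arylborate 3 (not isolated)
Conditions: n-BuLi, TMEDA, THF, 0 °C; B(OMe)3, −78 °C to rt; then AcOH, 30% H2O2, 0 °C to rt
Reagents that add atoms: hydrogen peroxide, OO
Why: Directed ortho-metalation next to a methoxy group lithiates the only kind of ring C–H present (C5 and C6 are equivalent) to give 2, borylation gives 3, and peroxide oxidation with aryl migration from boron to oxygen turns the C–B bond into C–OH (lithiation–borylation–oxidation), with no stereocentre formed.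

Step 2
Reactants: 4 2,3,4,5-tetramethoxyphenol
Product: 6 2-hydroxy-3,4,5,6-tetramethoxybenzaldehyde, via salicyl alcohol 5 (not isolated)
Conditions: (CH2O)n, MgCl2, Et3N, MeCN, reflux; then 1 M HCl
Reagents that add atoms: paraformaldehyde (as formaldehyde), C=O
Why: In this magnesium-mediated ortho-formylation (Casnati–Skattebøl reaction) the magnesium phenoxide delivers formaldehyde to the single free ring carbon, which lies ortho to the hydroxyl, and the hydroxymethyl intermediate 5 is oxidised to the aldehyde by Oppenauer-type hydride transfer to a second formaldehyde, with no stereocentre formed.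

Step 3
Reactants: 6 2-hydroxy-3,4,5,6-tetramethoxybenzaldehyde; 7 (E)-1-methoxy-4-(2-nitrovinyl)benzene
Product: 10 rac-5,6,7,8-tetramethoxy-2-(4-methoxyphenyl)-3-nitro-2H-chromene, via oxa-Michael adduct 8 (not isolated), via nitrochromanol 9 (not isolated)
Conditions: 7 (1.5 equiv), DABCO (0.5 equiv), MeCN (concentrated), 50 °C
Reagents that add atoms: none
Why: DABCO deprotonates the phenol of 6, the phenoxide adds to the anisyl-bearing β-carbon of 7 to form O1–C2 (adduct 8), the nitronate of 8 attacks the neighbouring aldehyde carbon to form C3–C4 (nitrochromanol 9), and E1cB loss of water gives the conjugated nitroalkene 10. The closest known reaction type is the amine-catalysed domino oxa-Michael–Henry condensation of salicylaldehydes with β-nitrostyrenes to 2-aryl-3-nitro-2H-chromenes. Ring C is closed in the Henry step by a 6-exo-trig attack of the nitronate carbon on the aldehyde C=O. The only stereocentre of 10, C2, is set in the oxa-Michael step with no controlling element (achiral catalyst, reversible addition), so 10 should be racemic, which is acceptable because C2 becomes sp2 in the target. The selectivity required is oxa-Michael before Henry with exclusive O-attack: the phenoxide is the only nucleophile the amine can generate and can add only β to the nitro group, the nitronate then lies within six-membered reach of the aldehyde, and the fully substituted ring A offers no competing C–H site. Excess 7 offsets amine-initiated oligomerisation, and the dehydration should pull the reversible addition steps forward despite the electron-rich aldehyde flanked on both sides.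

Step 4
Reactants: 10 rac-5,6,7,8-tetramethoxy-2-(4-methoxyphenyl)-3-nitro-2H-chromene
Product: 11 rac-3,4-epoxy-5,6,7,8-tetramethoxy-2-(4-methoxyphenyl)-3-nitrochroman (oxirane oxygen trans to the C2 aryl group)
Conditions: 30% H2O2, 2 M NaOH (0.5 equiv), THF–H2O (no alcohol), 0 °C, short contact; cold extraction, crude used directly
Reagents that add atoms: hydrogen peroxide, OO
Why: In this Weitz–Scheffer-type nucleophilic epoxidation hydroperoxide adds to C4 of the nitroalkene and the C3 carbanion closes onto the peroxide oxygen with loss of hydroxide; the oxirane is cis-fused by necessity, attack anti to the C2 aryl group should favour the trans isomer, and both new stereocentres (C3, C4) are removed in step 5, so either diastereomer serves.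

Step 5
Reactants: 11 rac-3,4-epoxy-5,6,7,8-tetramethoxy-2-(4-methoxyphenyl)-3-nitrochroman
Product: 13 3-hydroxy-5,6,7,8-tetramethoxy-2-(4-methoxyphenyl)-4H-chromen-4-one, via acyloin 12 (not isolated)
Conditions: NaHCO3, THF–H2O, N2, 40 °C; then Cu(OAc)2·H2O (0.3 equiv), air, rt; aq. EDTA work-up
Reagents that add atoms: water, O
Why: Water opens the α-nitro epoxide at the alkoxy-activated benzylic C4 and the C3 alkoxide expels nitrite (nitro epoxide to α-hydroxy ketone hydrolysis) to give acyloin 12, which Cu(OAc)2 with air as terminal oxidant (divalent copper regenerated from monovalent copper) dehydrogenates to the 3,4-dicarbonyl level (acyloin oxidation), and this exists as its aromatic enol, the flavonol, with all stereocentres erased.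

Compound list
1 | 1,2,3,4-tetramethoxybenzene | COc1ccc(OC)c(OC)c1OC | starting material
2 | (2,3,4,5-tetramethoxyphenyl)lithium | [Li]c1cc(OC)c(OC)c(OC)c1OC | intermediate (not isolated)
3 | lithium trimethoxy(2,3,4,5-tetramethoxyphenyl)borate | [Li+].CO[B-](OC)(OC)c1cc(OC)c(OC)c(OC)c1OC | intermediate (not isolated)
4 | 2,3,4,5-tetramethoxyphenol | COc1cc(O)c(OC)c(OC)c1OC | intermediate
5 | 2-(hydroxymethyl)-3,4,5,6-tetramethoxyphenol (present as its magnesium alkoxide) | COc1c(O)c(CO)c(OC)c(OC)c1OC | intermediate (not isolated)
6 | 2-hydroxy-3,4,5,6-tetramethoxybenzaldehyde | COc1c(O)c(C=O)c(OC)c(OC)c1OC | intermediate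
7 | (E)-1-methoxy-4-(2-nitrovinyl)benzene (4-methoxy-β-nitrostyrene) | COc1ccc(/C=C/[N+](=O)[O-])cc1 | starting material
8 | 2-[1-(4-methoxyphenyl)-2-nitroethoxy]-3,4,5,6-tetramethoxybenzaldehyde (racemic; (S) enantiomer drawn) | COc1ccc([C@@H](C[N+](=O)[O-])Oc2c(OC)c(OC)c(OC)c(OC)c2C=O)cc1 | intermediate (not isolated)
9 | 5,6,7,8-tetramethoxy-2-(4-methoxyphenyl)-3-nitrochroman-4-ol (racemic; mixture of C3/C4 diastereomers, those centres left undefined) | COc1ccc([C@@H]2Oc3c(OC)c(OC)c(OC)c(OC)c3C(O)C2[N+](=O)[O-])cc1 | intermediate (not isolated)
10 | 5,6,7,8-tetramethoxy-2-(4-methoxyphenyl)-3-nitro-2H-chromene (racemic; (2S) enantiomer drawn) | COc1ccc([C@@H]2Oc3c(OC)c(OC)c(OC)c(OC)c3C=C2[N+](=O)[O-])cc1 | intermediate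
11 | 3,4-epoxy-5,6,7,8-tetramethoxy-2-(4-methoxyphenyl)-3-nitrochroman, i.e. 4,5,6,7-tetramethoxy-2-(4-methoxyphenyl)-1a-nitro-1a,7b-dihydro-2H-oxireno[2,3-c]chromene (racemic; oxirane oxygen trans to the 2-aryl group; one enantiomer drawn) | COc1ccc([C@@H]2Oc3c(OC)c(OC)c(OC)c(OC)c3[C@H]4O[C@@]24[N+](=O)[O-])cc1 | intermediate
12 | 4-hydroxy-5,6,7,8-tetramethoxy-2-(4-methoxyphenyl)chroman-3-one (racemic; C2/C4 diastereomer mixture expected, so no descriptors given) | COc1ccc(C2Oc3c(OC)c(OC)c(OC)c(OC)c3C(O)C2=O)cc1 | intermediate (not isolated)
13 | 3-hydroxy-5,6,7,8-tetramethoxy-2-(4-methoxyphenyl)-4H-chromen-4-one (achiral) | COc1ccc(-c2oc3c(OC)c(OC)c(OC)c(OC)c3c(=O)c2O)cc1 | target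

Total step count: 5. Longest linear sequence: 5 steps (1 to 13); 7 enters at step 3.

Steps most likely to fail

1. Step 3. The Henry closure and dehydration may stall on the electron-rich aldehyde, which is flanked by the phenol and a methoxy group, while the nitrostyrene is consumed by amine-initiated oligomerisation. Fallback (sets out from 4, returns at 13): ring C is built by the classical flavone route and C3 is oxygenated last. C-Acetylation of 4 at its only free carbon (Ac2O, BF3·OEt2, 80 °C) should give 1-(2-hydroxy-3,4,5,6-tetramethoxyphenyl)ethan-1-one F1. Claisen–Schmidt condensation with 4-methoxybenzaldehyde (KOH, EtOH) should give (E)-1-(2-hydroxy-3,4,5,6-tetramethoxyphenyl)-3-(4-methoxyphenyl)prop-2-en-1-one F2. Catalytic I2 in DMSO at 120 °C should cyclise and dehydrogenate this to 5,6,7,8-tetramethoxy-2-(4-methoxyphenyl)-4H-chromen-4-one F3, a six-membered closure not diverted to the aurone. DMDO in acetone should epoxidise C2=C3 to racemic 2,3-epoxy-5,6,7,8-tetramethoxy-2-(4-methoxyphenyl)chroman-4-one F4, which should open to 13 on brief treatment with p-TsOH.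

2. Step 4. After hydroperoxide addition the C3 carbanion may expel the ring phenoxide (ring opening) instead of closing the oxirane, base may shift the double bond to the 4H-chromene, or the labile oxirane may open during work-up. Fallback (sets out from 10, returns at 13): the nitro group is converted reductively instead of oxidatively. Fe powder in AcOH–EtOH at 80 °C should reduce the nitroalkene through to the ketone, racemic 5,6,7,8-tetramethoxy-2-(4-methoxyphenyl)chroman-3-one F5. SeO2 in wet dioxane at 80 °C (Riley oxidation of the benzylic C4 methylene next to the ketone) should then raise C4 to the carbonyl level, and enolisation gives 13.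

3. Step 5. Ionisation at C4 to a flavylium-type cation with subsequent ring opening, or oxidative C–C cleavage of the enediolate or of the copper flavonolate, may outrun clean dehydrogenation. Fallback (sets out from 11, returns at 13): the acyloin is first moved into a stable tautomer and then dehydrogenated without metal. Prolonged hydrolysis of 11 under N2 (NaHCO3, THF–H2O, 50 °C) should give 12 and allow its α-ketol tautomerisation through the enediol to the conjugated aryl ketone, racemic trans-3-hydroxy-5,6,7,8-tetramethoxy-2-(4-methoxyphenyl)chroman-4-one F6, which can be isolated. I2 and KOAc in AcOH at reflux should then dehydrogenate C2–C3 to 13.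

Further compounds
F1 | step 3 | 1-(2-hydroxy-3,4,5,6-tetramethoxyphenyl)ethan-1-one | CC(=O)c1c(O)c(OC)c(OC)c(OC)c1OC
F2 | step 3 | (E)-1-(2-hydroxy-3,4,5,6-tetramethoxyphenyl)-3-(4-methoxyphenyl)prop-2-en-1-one | COc1ccc(/C=C/C(=O)c2c(O)c(OC)c(OC)c(OC)c2OC)cc1
F3 | step 3 | 5,6,7,8-tetramethoxy-2-(4-methoxyphenyl)-4H-chromen-4-one | COc1ccc(-c2cc(=O)c3c(OC)c(OC)c(OC)c(OC)c3o2)cc1
F4 | step 3 | 2,3-epoxy-5,6,7,8-tetramethoxy-2-(4-methoxyphenyl)chroman-4-one (racemic, cis-fused oxirane, one enantiomer drawn) | COc1ccc([C@@]23O[C@@H]2C(=O)c2c(OC)c(OC)c(OC)c(OC)c2O3)cc1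
F5 | step 4 | 5,6,7,8-tetramethoxy-2-(4-methoxyphenyl)chroman-3-one (racemic, one enantiomer drawn) | COc1ccc([C@@H]2Oc3c(OC)c(OC)c(OC)c(OC)c3CC2=O)cc1
F6 | step 5 | trans-3-hydroxy-5,6,7,8-tetramethoxy-2-(4-methoxyphenyl)chroman-4-one (racemic, one enantiomer drawn) | COc1ccc([C@@H]2Oc3c(OC)c(OC)c(OC)c(OC)c3C(=O)[C@H]2O)cc1
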